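The five ring atoms of the imidazole (N1 bearing CH3, C2 bearing the exocyclic nitrogen, N3, C4, C5) all come from creatinine. C5, the methylene next to N1, receives the hydroquinone-derived benzyl group by aldol condensation and hydrogenation. The route then rests on the C4–CH2 bond. The C4 lactam carbonyl is locked as an aromatic imidazol-4-yl triflate and exchanged for the 4-methoxybenzyl group by Negishi coupling, which completes the tetrasubstituted imidazole core in one operation. The precursor is a 1-methyl-5-benzylimidazol-4-yl triflate with no N–H or O–H bond: the amino group is a dimethylformamidine and the hydroquinone a bis-MOM ether. The dehydrohydantoin is attached last.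

Key step: step 9

Assumption: the benzylidene intermediate may form as an E/Z mixture (E drawn) and the two C5-sp3 intermediates after it are racemic, which is immaterial because C5 becomes sp2 again on triflation; 1-methylparabanic acid has a single N–H and therefore takes up one silyl group.

Step 1
Reactants: 1 2,3-dimethoxy-1,4-benzoquinone
Product: 2 2,3-dimethoxybenzene-1,4-diol
Conditions: Na2S2O4, EtOAc/H2O, 25 °C, Ar
Reagents that add atoms: none
Why: Dithionite delivers two electrons and water two protons to the quinone (quinone-to-hydroquinone reduction), a fast reaction that leaves the two methyl ethers untouched.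

Step 2
Reactants: 2 2,3-dimethoxybenzene-1,4-diol
Product: 3 1,4-bis(methoxymethoxy)-2,3-dimethoxybenzene
Conditions: MOMCl, iPr2NEt, CH2Cl2, 0 → 25 °C, Ar
Reagents that add atoms: chloromethyl methyl ether (MOMCl), COCCl
Why: Double O-alkylation of the phenols with an α-chloro ether (MOM protection) gives acetals that withstand the organolithium, amine, hydrogenation, strong-base and organozinc steps ahead and that direct the next metalation.

Step 3
Reactants: 3 1,4-bis(methoxymethoxy)-2,3-dimethoxybenzene
Product: 5 2,5-bis(methoxymethoxy)-3,4-dimethoxybenzaldehyde, via aryllithium 4 (not isolated)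
Conditions: n-BuLi, TMEDA, THF, −78 → 0 °C; DMF, −78 → 0 °C; H2O
Reagents that add atoms: N,N-dimethylformamide, CN(C)C=O; n-butyllithium, [Li]CCCC (lithium of 4 only)
Why: Directed ortho-metalation next to an OMOM group followed by formylation with DMF can give only one aldehyde, because the two free ring positions of 3 are equivalent by symmetry.

Step 4
Reactants: 5 2,5-bis(methoxymethoxy)-3,4-dimethoxybenzaldehyde; 6 creatinine
Product: 7 (E)-2-amino-5-[2,5-bis(methoxymethoxy)-3,4-dimethoxybenzylidene]-1-methyl-1,5-dihydro-4H-imidazol-4-one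
Conditions: piperidine, 105 °C, Ar
Reagents that add atoms: none
Why: Knoevenagel-type aldol condensation at the acidic C5 methylene of creatinine is the classical reaction of this lactam with aromatic aldehydes, and the amine medium keeps the acetals intact while placing the aryl-CH unit on the ring carbon next to N1.

Step 5
Reactants: 7 the benzylidene creatinine
Product: 8 racemic 2-amino-5-[2,5-bis(methoxymethoxy)-3,4-dimethoxybenzyl]-1-methyl-1,5-dihydro-4H-imidazol-4-one
Conditions: H2 (3 atm), 10% Pd/C, MeOH/THF, 25 °C
Reagents that add atoms: none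
Why: Heterogeneous catalytic hydrogenation saturates the polarised exocyclic C=C bond without touching aryl ethers or acetals; the new C5 centre is formed without control as a racemate and is erased in step 7.

Step 6
Reactants: 8 the 5-benzylcreatinine
Product: 9 racemic N'-{5-[2,5-bis(methoxymethoxy)-3,4-dimethoxybenzyl]-1-methyl-4-oxo-4,5-dihydro-1H-imidazol-2-yl}-N,N-dimethylformimidamide
Conditions: Me2NCH(OMe)2, DMF, 50 °C
Reagents that add atoms: N,N-dimethylformamide dimethyl acetal, COC(OC)N(C)C
Why: Condensation of the primary amino group with an amide acetal (formamidine protection) removes both N–H bonds, and it is placed after the hydrogenation because C5, now tertiary, can no longer form an enaminone with the reagent.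

Step 7
Reactants: 9 the formamidine-protected imidazolone
Product: 11 2-{[(dimethylamino)methylidene]amino}-1-methyl-5-[2,5-bis(methoxymethoxy)-3,4-dimethoxybenzyl]-1H-imidazol-4-yl trifluoromethanesulfonate, via potassium imidazol-4-olate 10 (not isolated)
Conditions: KN(SiMe3)2, THF, −78 °C; PhNTf2, −78 → 0 °C, Ar
Reagents that add atoms: N-phenylbis(trifluoromethanesulfonimide) (PhNTf2), O=S(=O)(N(c1ccccc1)S(=O)(=O)C(F)(F)F)C(F)(F)F; KN(SiMe3)2, C[Si](C)(C)[N-][Si](C)(C)C.[K+] (potassium of 10 only)
Why: Enolate O-triflation with aromatisation, the reaction type that converts oxazol-4(5H)-ones and thiazol-4(5H)-ones into azol-4-yl triflates, should work because loss of the C5 proton gives an aromatic 4-oxidoimidazole whose only other anionic site, C5, is fully substituted and would lose aromaticity on attack.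

Step 8
Reactants: 12 4-methoxybenzyl chloride
Product: 13 4-methoxybenzylzinc chloride (THF solution, LiCl complex, titrated and used as such)
Conditions: Zn dust (activated with BrCH2CH2Br and Me3SiCl), LiCl, THF, 25 °C
Reagents that add atoms: zinc, [Zn]
Why: Direct insertion of zinc into the benzylic C–Cl bond, accelerated and solubilised by LiCl, is a standard preparation of benzylic zinc chlorides and proceeds at room temperature, where Wurtz coupling stays minor.

Step 9
Reactants: 11 the imidazol-4-yl triflate; 13 4-methoxybenzylzinc chloride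
Product: 14 N'-{5-[2,5-bis(methoxymethoxy)-3,4-dimethoxybenzyl]-4-(4-methoxybenzyl)-1-methyl-1H-imidazol-2-yl}-N,N-dimethylformimidamide
Conditions: Pd(OAc)2 (5 mol%), SPhos (10 mol%), THF, slow addition of 13, 25 → 50 °C, Ar
Reagents that add atoms: none
Why: Proposed new method: zerovalent palladium carrying the electron-rich biaryl phosphine should insert into the C4–O bond of 11, helped by the pyridine-type N3 next to C4 much as in 2-pyridyl triflates, to give an imidazol-4-yl complex of divalent palladium; the 4-methoxybenzyl group then passes from zinc to palladium and reductive elimination forms the C4–CH2 bond. The closest known reaction type is the Negishi coupling of heteroaryl triflates (for example pyridyl and quinolyl triflates) with benzylic zinc halides, whereas an imidazol-4-yl triflate derived from a lactam has not been used in this way. No ring is closed and no stereocentre is created. The step needs chemoselectivity only, and the substrate secures it: 11 has a single C(sp2)–X site, no N–H or O–H bond that could quench 13, and its amidine and acetal groups ignore an organozinc. Because the 2-amidinoimidazole is donor-rich and therefore a slow electrophile, SPhos and the LiCl carried by 13 are preferred to a triarylphosphine catalyst. The benzyl group has no β-hydrogen, and slow addition of 13 should hold bibenzyl formation down.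

Step 10
Reactants: 14 the doubly benzylated formamidine
Product: 16 5-{[2-amino-4-(4-methoxybenzyl)-1-methyl-1H-imidazol-5-yl]methyl}-2,3-dimethoxybenzene-1,4-diol, via MOM-protected aminoimidazole 15 (not isolated)
Conditions: N2H4·H2O, EtOH, 70 °C, evaporate; then HCl (1.25 M in MeOH), 40 °C, Ar; degassed aq NaHCO3/Na2S2O4, EtOAc extraction
Reagents that add atoms: none
Why: Transamidination by hydrazine frees the 2-amino group while the acetals are still in place, and brief acid-catalysed acetal exchange with methanol then unmasks the hydroquinone, whose aminoimidazolium salt is stable to acid, before the acid-labile dehydrohydantoin exists.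

Step 11
Reactants: 16 the aminoimidazole hydroquinone; 17 1-methylparabanic acid
Product: 21 naamidine E, via N-silyl methylparabanic acid 18 (not isolated), via bis-silyl aminoimidazole 19 (not isolated), via bis-silyl naamidine E 20 (not isolated)
Conditions: 17, BSA, MeCN, 80 °C, evaporate; 16, BSA, toluene, 25 °C; combine, 110 °C, Ar; then MeOH, citric acid (cat.), 25 °C
Reagents that add atoms: N,O-bis(trimethylsilyl)acetamide (BSA), CC(=N[Si](C)(C)C)O[Si](C)(C)C (silyl groups of 18, 19 and 20 only; none remains in 21)
Why: Addition–elimination of the 2-amino group at C4 of 18 (the carbonyl next to the silylated nitrogen, activated as its O-silyl imidate tautomer) is the known way to turn 2-aminoimidazoles, phenol-bearing ones included, into 2-(dehydrohydantoinyl)amino derivatives, and transient silylation shields the hydroquinone from oxidation until the mild methanolysis at the end.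

Compound list
1 | 2,3-dimethoxy-1,4-benzoquinone | COC1=C(OC)C(=O)C=CC1=O | starting material
2 | 2,3-dimethoxybenzene-1,4-diol | COc1c(O)ccc(O)c1OC | intermediate
3 | 1,4-bis(methoxymethoxy)-2,3-dimethoxybenzene | COCOc1ccc(OCOC)c(OC)c1OC | intermediate
4 | 2,5-bis(methoxymethoxy)-3,4-dimethoxyphenyllithium | [Li]c1cc(OCOC)c(OC)c(OC)c1OCOC | intermediate
5 | 2,5-bis(methoxymethoxy)-3,4-dimethoxybenzaldehyde | O=Cc1cc(OCOC)c(OC)c(OC)c1OCOC | intermediate
6 | creatinine | CN1CC(=O)N=C1N | starting material
7 | (E)-2-amino-5-[2,5-bis(methoxymethoxy)-3,4-dimethoxybenzylidene]-1-methyl-1,5-dihydro-4H-imidazol-4-one | CN1C(N)=NC(=O)/C1=C\c1cc(OCOC)c(OC)c(OC)c1OCOC | intermediate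
8 | racemic 2-amino-5-[2,5-bis(methoxymethoxy)-3,4-dimethoxybenzyl]-1-methyl-1,5-dihydro-4H-imidazol-4-one | CN1C(N)=NC(=O)C1Cc1cc(OCOC)c(OC)c(OC)c1OCOC | intermediate
9 | racemic N'-{5-[2,5-bis(methoxymethoxy)-3,4-dimethoxybenzyl]-1-methyl-4-oxo-4,5-dihydro-1H-imidazol-2-yl}-N,N-dimethylformimidamide | CN(C)C=NC1=NC(=O)C(Cc2cc(OCOC)c(OC)c(OC)c2OCOC)N1C | intermediate
10 | potassium 2-{[(dimethylamino)methylidene]amino}-1-methyl-5-[2,5-bis(methoxymethoxy)-3,4-dimethoxybenzyl]-1H-imidazol-4-olate | CN(C)C=Nc1nc([O-])c(Cc2cc(OCOC)c(OC)c(OC)c2OCOC)n1C.[K+] | intermediate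
11 | 2-{[(dimethylamino)methylidene]amino}-1-methyl-5-[2,5-bis(methoxymethoxy)-3,4-dimethoxybenzyl]-1H-imidazol-4-yl trifluoromethanesulfonate | CN(C)C=Nc1nc(OS(=O)(=O)C(F)(F)F)c(Cc2cc(OCOC)c(OC)c(OC)c2OCOC)n1C | intermediate
12 | 4-methoxybenzyl chloride | COc1ccc(CCl)cc1 | starting material
13 | 4-methoxybenzylzinc chloride (LiCl complex in THF) | COc1ccc(C[Zn]Cl)cc1 | intermediate
14 | N'-{5-[2,5-bis(methoxymethoxy)-3,4-dimethoxybenzyl]-4-(4-methoxybenzyl)-1-methyl-1H-imidazol-2-yl}-N,N-dimethylformimidamide | COc1ccc(Cc2nc(N=CN(C)C)n(C)c2Cc2cc(OCOC)c(OC)c(OC)c2OCOC)cc1 | intermediate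
15 | 5-[2,5-bis(methoxymethoxy)-3,4-dimethoxybenzyl]-4-(4-methoxybenzyl)-1-methyl-1H-imidazol-2-amine | COc1ccc(Cc2nc(N)n(C)c2Cc2cc(OCOC)c(OC)c(OC)c2OCOC)cc1 | intermediate
16 | 5-{[2-amino-4-(4-methoxybenzyl)-1-methyl-1H-imidazol-5-yl]methyl}-2,3-dimethoxybenzene-1,4-diol | COc1ccc(Cc2nc(N)n(C)c2Cc2cc(O)c(OC)c(OC)c2O)cc1 | intermediate
17 | 1-methylparabanic acid (1-methylimidazolidine-2,4,5-trione) | CN1C(=O)C(=O)NC1=O | starting material
18 | 1-methyl-3-(trimethylsilyl)imidazolidine-2,4,5-trione (reacts through its 4-O-silyl imidate tautomer) | CN1C(=O)C(=O)N([Si](C)(C)C)C1=O | intermediate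
19 | bis(O-trimethylsilyl) ether of 16 | COc1ccc(Cc2nc(N)n(C)c2Cc2cc(O[Si](C)(C)C)c(OC)c(OC)c2O[Si](C)(C)C)cc1 | intermediate
20 | bis(O-trimethylsilyl) ether of naamidine E | COc1ccc(Cc2nc(NC3=NC(=O)N(C)C3=O)n(C)c2Cc2cc(O[Si](C)(C)C)c(OC)c(OC)c2O[Si](C)(C)C)cc1 | intermediate
21 | naamidine E | COc1ccc(Cc2nc(NC3=NC(=O)N(C)C3=O)n(C)c2Cc2cc(O)c(OC)c(OC)c2O)cc1 | target

Total step count: 11. Longest linear sequence: 10 steps (1 to 21 through steps 1–7 and 9–11). Step 8 is the only side branch.

Steps most likely to fail

1. Step 9. Oxidative addition into the donor-rich C4–O bond may be too slow. Sulfur–oxygen cleavage back to the imidazolone and homocoupling of the zinc reagent would then take over. The fallback builds the imidazole from an acyclic precursor by known reactions instead of functionalising the lactam.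
- It sets out from 8. Hot aqueous Ba(OH)2 opens the creatinine ring to the racemic N-methyl amino acid F1.
- Boc2O gives the N-Boc acid F2, and coupling with MeNHOMe·HCl (EDC, HOBt, iPr2NEt) gives the Weinreb amide F3.
- 4-Methoxybenzylmagnesium chloride F4, made from 12 and Mg in THF at 0 °C, adds once to give the N-Boc-N-methylamino ketone F5.
- Methanolic HCl removes the Boc group and both MOM groups to give the α-methylamino ketone F6, kept as its hydrochloride under argon.
- Condensation with cyanamide in aqueous EtOH at pH 4–5 and 95 °C closes the 2-aminoimidazole with the same substituent placement.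
- It comes back to the route at 16.

2. Step 7. The ambident anion may be sulfonylated away from oxygen, or the triflyl group may be lost by hydrolysis during isolation. The fallback activates C4 through sulfur instead of oxygen.
- It sets out from 9. Lawesson's reagent (toluene, 80 °C) gives the 4-thioxo compound F7.
- MeI and K2CO3 in acetone alkylate the soft sulfur with aromatisation to give the bench-stable 4-(methylthio)imidazole F8.
- F8 is joined to 13 by the Pd(OAc)2/SPhos-catalysed coupling known for N-heteroaryl methyl thioethers with benzylic zinc reagents.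
- It comes back to the route at 14.

3. Step 11. The hydroquinone may oxidise in air at reflux, or silylation may be incomplete and leave poorly soluble material, which would erode the final condensation. The fallback keeps the acetals on through that condensation.
- It sets out from 15, this time isolated after the hydrazine stage of step 10.
- 15 and 18 in toluene at 110 °C give bis-MOM naamidine E F9.
- Me3SiBr in CH2Cl2 at −30 → 0 °C exchanges both acetals for silyl ethers under anhydrous conditions, which spares the hydrolysis-prone acylamidine.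
- It comes back to the route at 20, which is methanolysed as in step 11.

Further compounds
F1 | step 9 | racemic 3-[2,5-bis(methoxymethoxy)-3,4-dimethoxyphenyl]-2-(methylamino)propanoic acid | CNC(Cc1cc(OCOC)c(OC)c(OC)c1OCOC)C(=O)O
F2 | step 9 | racemic N-Boc derivative of F1 | CN(C(=O)OC(C)(C)C)C(Cc1cc(OCOC)c(OC)c(OC)c1OCOC)C(=O)O
F3 | step 9 | racemic N-methoxy-N-methyl amide of F2 | CON(C)C(=O)C(Cc1cc(OCOC)c(OC)c(OC)c1OCOC)N(C)C(=O)OC(C)(C)C
F4 | step 9 | 4-methoxybenzylmagnesium chloride | COc1ccc(C[Mg]Cl)cc1
F5 | step 9 | racemic tert-butyl {1-[2,5-bis(methoxymethoxy)-3,4-dimethoxyphenyl]-4-(4-methoxyphenyl)-3-oxobutan-2-yl}(methyl)carbamate | COc1ccc(CC(=O)C(Cc2cc(OCOC)c(OC)c(OC)c2OCOC)N(C)C(=O)OC(C)(C)C)cc1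
F6 | step 9 | racemic 4-(2,5-dihydroxy-3,4-dimethoxyphenyl)-1-(4-methoxyphenyl)-3-(methylamino)butan-2-one (handled as hydrochloride) | CNC(Cc1cc(O)c(OC)c(OC)c1O)C(=O)Cc1ccc(OC)cc1
F7 | step 7 | racemic 4-thioxo analogue of 9 | CN(C)C=NC1=NC(=S)C(Cc2cc(OCOC)c(OC)c(OC)c2OCOC)N1C
F8 | step 7 | N'-{5-[2,5-bis(methoxymethoxy)-3,4-dimethoxybenzyl]-1-methyl-4-(methylsulfanyl)-1H-imidazol-2-yl}-N,N-dimethylformimidamide | CSc1nc(N=CN(C)C)n(C)c1Cc1cc(OCOC)c(OC)c(OC)c1OCOC
F9 | step 11 | bis(O-methoxymethyl) ether of naamidine E | COc1ccc(Cc2nc(NC3=NC(=O)N(C)C3=O)n(C)c2Cc2cc(OCOC)c(OC)c(OC)c2OCOC)cc1
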